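## Retrosynthetic overview
1. Target 27 ⇒ tert-butyl ester 26 (acidolysis) ⇒ acyclic triene 23. One endo intramolecular Diels–Alder reaction closes rings A and B together (bonds C4a–C8a and C1–C2) and sets C1, C2, C4a and C8a.
2. 23 ⇒ α-acyloxy aldehyde 14 + dienyl iodide 20 (C5–C4a bond, Nozaki–Hiyama–Kishi coupling, sets C5).
3. Key disconnection: the C6–O(acyl) bond of 14 ⇒ enone aldehyde 12 + glutaconic half ester 7, used as its peroxide 13. An enamine-catalysed acyloxy transfer sets C6 and delivers the whole side chain.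
4. 12 ⇐ (R)-β-citronellene 8 + methyl vinyl ketone 11. 20 ⇐ tiglic acid 15. 7 ⇐ tert-butyl acetoacetate 1 + ClZnCH2CO2tBu 4.

Assumption: the decalin locants used throughout are C1 (acetyl), C2 (sec-butyl), C3=C4, C4a, C5 (OH), C6 (acyloxy), C7, C8 (methyl), C8a, and (R)-β-citronellene of high ee is taken as a catalogue item.

## Route

Step 1
Reactants: 1 tert-butyl acetoacetate
Product: 2 tert-butyl (2E)-3-(tosyloxy)but-2-enoate
Conditions: TsCl (1.5 equiv), N-methylimidazole (1.5 equiv), Et3N (1.5 equiv), CH2Cl2, 0 °C → rt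
Reagents that add atoms: p-toluenesulfonyl chloride, Cc1ccc(cc1)S(=O)(=O)Cl
Why: Stereoselective enol tosylation of a β-keto ester by the N-tosylimidazolium salt, in which the non-chelating amine base gives the E enol tosylate (methyl cis to the ester), the geometry later needed in the side chain.

Step 2
Reactants: 2 tert-butyl (2E)-3-(tosyloxy)but-2-enoate
Product: 3 (2E)-3-(tosyloxy)but-2-enoic acid
Conditions: TFA/CH2Cl2 (1:3), 0 °C → rt
Reagents that add atoms: none
Why: Acidolysis of a tert-butyl ester (loss of isobutene) leaves the acid-stable enol tosylate and its E geometry untouched and frees the conjugated carboxyl group before the second tert-butyl ester is brought in.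

Step 3
Reactants: 3 (2E)-3-(tosyloxy)but-2-enoic acid; 4 (2-tert-butoxy-2-oxoethyl)zinc chloride (0.5 M solution)
Product: 7 (2E)-5-tert-butoxy-3-methyl-5-oxopent-2-enoic acid, via chlorozinc tosyloxybutenoate 5 (not isolated), via chlorozinc salt of the half ester 6 (not isolated)
Conditions: 4 (2.4 equiv), Pd(OAc)2 (3 mol %), XPhos (6 mol %), THF, 0 → 45 °C; cold 1 M HCl
Reagents that add atoms: none
Why: Negishi coupling of a Reformatsky reagent in which the first equivalent only deprotonates the acid, zerovalent palladium inserts into the C–OTs bond and reductive elimination occurs with retention (E kept), and the carboxylate charge lowers the acidity of the new CH2 so that the double bond is not scrambled.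

Step 4
Reactants: 8 (3R)-3,7-dimethylocta-1,6-diene ((R)-β-citronellene)
Product: 10 (4R)-4-methylhex-5-enal, via secondary ozonide 9 (not isolated)
Conditions: O3 (1.0 equiv, Sudan red end point), CH2Cl2, −78 °C; Me2S, −78 °C → rt
Reagents that add atoms: ozone, [O-][O+]=O
Why: Chemoselective Criegee ozonolysis, because the electron-rich trisubstituted alkene reacts far faster than the vinyl group, and the methyl-bearing centre (future C8, R) is not touched.

Step 5
Reactants: 10 (4R)-4-methylhex-5-enal; 11 methyl vinyl ketone (3 equiv)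
Product: 12 (4R,5E)-4-methyl-7-oxooct-5-enal
Conditions: second-generation Hoveyda–Grubbs catalyst (2.5 mol %), CH2Cl2, 40 °C
Reagents that add atoms: none
Why: Olefin cross-metathesis between a terminal olefin and an electron-poor enone partner is selective for the cross product and gives the E enone under thermodynamic control, with the aldehyde tolerated.

Step 6
Reactants: 7 (2E)-5-tert-butoxy-3-methyl-5-oxopent-2-enoic acid; 12 (4R,5E)-4-methyl-7-oxooct-5-enal
Product: 14 5-tert-butyl 1-[(2R,4R,5E)-4-methyl-1,7-dioxooct-5-en-2-yl] (2E)-3-methylpent-2-enedioate, via bis(alkenoyl) peroxide 13 (not isolated)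
Conditions: 7 (2.4 equiv), urea·H2O2 (1.2 equiv), DCC (2.4 equiv), CH2Cl2, −10 °C, filter; filtrate + 12 (1.0 equiv), (R)-2-[diphenyl(trimethylsilyloxy)methyl]pyrrolidine (15 mol %), hydroquinone (10 mol %), THF, 0 °C
Reagents that add atoms: urea–hydrogen peroxide, OO.NC(N)=O
Why: Proposed new method: enamine-catalysed asymmetric transfer of a functionalised alkenoyloxy group from a symmetrical bis(alkenoyl) peroxide made in the flask by carbodiimide coupling of 7 to H2O2, in which the E-enamine of 12 attacks the O–O σ* orbital through the face not shielded by the diphenyl(silyloxy)methyl group (SN2 at oxygen, carboxylate of 7 as leaving group) and hydrolysis of the α-acyloxy iminium ion releases 14 with the new C–O bond and the R centre that becomes C6, while the conjugated sp2 acyl group makes 13 electronically like dibenzoyl peroxide (no easy decarboxylation) and its symmetry excludes transfer of a wrong acyloxy group; the closest known reaction type is the amine-catalysed asymmetric α-benzoyloxylation of aldehydes by dibenzoyl peroxide.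

Step 7
Reactants: 15 tiglic acid ((2E)-2-methylbut-2-enoic acid)
Product: 16 (2R)-2-methylbutanoic acid
Conditions: H2 (4 atm), Ru(OAc)2[(R)-H8-BINAP] (0.5 mol %), MeOH, 20 °C
Reagents that add atoms: none
Why: Carboxylate-directed asymmetric hydrogenation of an α,β-unsaturated acid, in which the R ligand gives the R acid (about 97% ee) and so sets the sec-butyl centre.

Step 8
Reactants: 16 (2R)-2-methylbutanoic acid
Product: 19 (2E,4R)-4-methylhex-2-enal, via acyl imidazolide 17 (not isolated), via (2R)-2-methylbutanal 18 (not isolated)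
Conditions: CDI (1.1 equiv), CH2Cl2, 0 °C → rt; iBu2AlH (2.1 equiv), −78 °C; aq. tartaric acid; dried organic layer + Ph3P=CHCHO (1.05 equiv), PhMe, CH2Cl2 distilled off, 70 °C
Reagents that add atoms: (triphenylphosphoranylidene)acetaldehyde, O=CC=P(c1ccccc1)(c1ccccc1)c1ccccc1
Why: Partial reduction of an acyl imidazolide stops at the aldehyde without loss of α-configuration, and the volatile aldehyde is trapped directly in a Wittig reaction whose stabilised ylide gives the E enal.

Step 9
Reactants: 19 (2E,4R)-4-methylhex-2-enal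
Product: 20 (1E,3E,5R)-1-iodo-5-methylhepta-1,3-diene
Conditions: CrCl2 (6 equiv), CHI3 (2 equiv), THF/dioxane, 0 °C → rt, dark
Reagents that add atoms: iodoform, IC(I)I
Why: Takai olefination, in which the geminal dichromium reagent from CHI3 adds to the aldehyde and eliminates to the E vinyl iodide, and the neutral medium spares the allylic stereocentre.

Step 10
Reactants: 14 α-acyloxy aldehyde; 20 (1E,3E,5R)-1-iodo-5-methylhepta-1,3-diene (1.5 equiv)
Product: 23 5-tert-butyl 1-[(3E,5R,7R,8S,9E,11E,13R)-8-hydroxy-5,13-dimethyl-2-oxopentadeca-3,9,11-trien-7-yl] (2E)-3-methylpent-2-enedioate, via dienylchromium dichloride 21 (not isolated), via chromium alkoxide 22 (not isolated)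
Conditions: CrCl2 (4 equiv), NiCl2 (1 mol %), DMSO/THF, 20 °C; water, work-up below 25 °C
Reagents that add atoms: none
Why: Nozaki–Hiyama–Kishi coupling, in which zerovalent nickel inserts into the C–I bond with retention and the dienyl group on trivalent chromium adds only to the aldehyde (ketone, enone and esters are left), with polar Felkin–Anh attack anti to the C–O(acyl) bond giving the 7,8-anti product and so the 8S carbinol (future C5).

Step 11
Reactants: 23 hydroxy triene
Product: 26 5-tert-butyl 1-[(1S,2S,4aR,5S,6R,8R,8aS)-1-acetyl-2-[(2R)-butan-2-yl]-5-hydroxy-8-methyl-1,2,4a,5,6,7,8,8a-octahydronaphthalen-6-yl] (2E)-3-methylpent-2-enedioate, via triene aluminium alkoxide 24 (not isolated), via decalin aluminium alkoxide 25 (not isolated)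
Conditions: Me2AlCl (3.5 equiv), CH2Cl2, −78 → −20 °C; aq. potassium sodium tartrate
Reagents that add atoms: none
Why: Lewis-acid-promoted intramolecular Diels–Alder reaction, in which one equivalent of Me2AlCl is taken up by the hydroxyl, further Me2AlCl binds the enone, and the (E,E)-diene adds to the (E)-enone through the endo chair-like transition state that keeps the C8 methyl and the C5 oxygen equatorial and only the C6 acyloxy group axial, giving the trans-decalin and setting C4a (R), C8a (S), C1 (S) and C2 (S) in one event.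

Step 12
Reactants: 26 decalin tert-butyl ester
Product: 27 (3E)-5-{[(1S,2S,4aR,5S,6R,8R,8aS)-1-acetyl-2-[(2R)-butan-2-yl]-5-hydroxy-8-methyl-1,2,4a,5,6,7,8,8a-octahydronaphthalen-6-yl]oxy}-3-methyl-5-oxopent-3-enoic acid (CNP0404452.1)
Conditions: TFA/CH2Cl2 (1:4), 0 °C → rt, 2 h; toluene azeotrope
Reagents that add atoms: none
Why: Acidolysis of the tert-butyl ester (isobutene loss) needs no base, so the secondary enoate ester, the E double bond, the C1 centre next to the ketone and the position of the acyl group on O6 are all preserved.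

## Compound list
1 | tert-butyl acetoacetate | CC(=O)CC(=O)OC(C)(C)C | starting material
2 | tert-butyl (2E)-3-(tosyloxy)but-2-enoate | C/C(OS(=O)(=O)c1ccc(C)cc1)=C\C(=O)OC(C)(C)C | intermediate
3 | (2E)-3-(tosyloxy)but-2-enoic acid | C/C(OS(=O)(=O)c1ccc(C)cc1)=C\C(=O)O | intermediate
4 | (2-tert-butoxy-2-oxoethyl)zinc chloride | CC(C)(C)OC(=O)C[Zn]Cl | starting material
5 | chlorozinc (2E)-3-(tosyloxy)but-2-enoate | C/C(OS(=O)(=O)c1ccc(C)cc1)=C\C(=O)O[Zn]Cl | intermediate
6 | chlorozinc (2E)-5-tert-butoxy-3-methyl-5-oxopent-2-enoate | CC(C)(C)OC(=O)C/C(C)=C/C(=O)O[Zn]Cl | intermediate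
7 | (2E)-5-tert-butoxy-3-methyl-5-oxopent-2-enoic acid | CC(C)(C)OC(=O)C/C(C)=C/C(=O)O | intermediate
8 | (3R)-3,7-dimethylocta-1,6-diene | C=C[C@H](C)CCC=C(C)C | starting material
9 | 3,3-dimethyl-5-[(3R)-3-methylpent-4-enyl]-1,2,4-trioxolane (epimers at C5) | C=C[C@H](C)CCC1OOC(C)(C)O1 | intermediate
10 | (4R)-4-methylhex-5-enal | C=C[C@H](C)CCC=O | intermediate
11 | methyl vinyl ketone | C=CC(C)=O | starting material
12 | (4R,5E)-4-methyl-7-oxooct-5-enal | CC(=O)/C=C/[C@H](C)CCC=O | intermediate
13 | bis[(2E)-5-tert-butoxy-3-methyl-5-oxopent-2-enoyl] peroxide | CC(C)(C)OC(=O)C/C(C)=C/C(=O)OOC(=O)/C=C(\C)CC(=O)OC(C)(C)C | intermediate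
14 | 5-tert-butyl 1-[(2R,4R,5E)-4-methyl-1,7-dioxooct-5-en-2-yl] (2E)-3-methylpent-2-enedioate | O=C[C@H](OC(=O)/C=C(\C)CC(=O)OC(C)(C)C)C[C@@H](C)/C=C/C(C)=O | intermediate
15 | tiglic acid | C/C=C(\C)C(=O)O | starting material
16 | (2R)-2-methylbutanoic acid | CC[C@@H](C)C(=O)O | intermediate
17 | 1-[(2R)-2-methylbutanoyl]imidazole | CC[C@@H](C)C(=O)n1ccnc1 | intermediate
18 | (2R)-2-methylbutanal | CC[C@@H](C)C=O | intermediate
19 | (2E,4R)-4-methylhex-2-enal | CC[C@@H](C)/C=C/C=O | intermediate
20 | (1E,3E,5R)-1-iodo-5-methylhepta-1,3-diene | CC[C@@H](C)/C=C/C=C/I | intermediate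
21 | dichloro[(1E,3E,5R)-5-methylhepta-1,3-dienyl]chromium | CC[C@@H](C)/C=C/C=C/[Cr](Cl)Cl | intermediate
22 | dichlorochromium alkoxide of 23 | CC[C@@H](C)/C=C/C=C/[C@H](O[Cr](Cl)Cl)[C@H](OC(=O)/C=C(\C)CC(=O)OC(C)(C)C)C[C@@H](C)/C=C/C(C)=O | intermediate
23 | hydroxy triene (3E,5R,7R,8S,9E,11E,13R), 7-O-[(2E)-5-tert-butoxy-3-methyl-5-oxopent-2-enoyl] | CC[C@@H](C)/C=C/C=C/[C@H](O)[C@H](OC(=O)/C=C(\C)CC(=O)OC(C)(C)C)C[C@@H](C)/C=C/C(C)=O | intermediate
24 | chloro(methyl)aluminium alkoxide of 23 | CC[C@@H](C)/C=C/C=C/[C@H](O[Al](C)Cl)[C@H](OC(=O)/C=C(\C)CC(=O)OC(C)(C)C)C[C@@H](C)/C=C/C(C)=O | intermediate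
25 | chloro(methyl)aluminium alkoxide of 26 | CC[C@@H](C)[C@H]1C=C[C@H]2[C@H](O[Al](C)Cl)[C@H](OC(=O)/C=C(\C)CC(=O)OC(C)(C)C)C[C@@H](C)[C@@H]2[C@H]1C(C)=O | intermediate
26 | trans-decalin tert-butyl ester (1S,2S,4aR,5S,6R,8R,8aS, sec-butyl R) | CC[C@@H](C)[C@H]1C=C[C@H]2[C@H](O)[C@H](OC(=O)/C=C(\C)CC(=O)OC(C)(C)C)C[C@@H](C)[C@@H]2[C@H]1C(C)=O | intermediate
27 | CNP0404452.1 | CC[C@@H](C)[C@H]1C=C[C@H]2[C@H](O)[C@H](OC(=O)/C=C(\C)CC(=O)O)C[C@@H](C)[C@@H]2[C@H]1C(C)=O | target

## Step count and risks
Total steps: 12. Longest linear sequence: 7 (steps 1, 2, 3, 6, 10, 11, 12).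

**Risk 1, step 6 (the proposed new step).**
- Possible failures:
  - The peroxide may N-acyloxylate the amine catalyst.
  - The acidic glutaconate CH2 may undergo Knoevenagel-type condensation with the aldehyde.
  - The ee may be lower than with dibenzoyl peroxide.
- The fallback uses known chemistry only. It sets out from 12 and comes back at 14.
- L-Proline-catalysed α-aminoxylation of 12 with nitrosobenzene (this catalyst gives the R centre) forms the α-anilinooxy aldehyde F1.
- NaBH4 at −40 °C in the same flask reduces F1 to the anilinooxy alcohol F2.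
- Zn dust in AcOH/THF cleaves the N–O bond to the 7,8-diol F3.
- TBSCl/imidazole silylates the primary hydroxyl to the silyl ether F4.
- Carbodiimide esterification of the secondary hydroxyl with 7 gives the silyloxy ester F5.
- HF·pyridine frees the primary alcohol F6.
- Immediate Dess–Martin oxidation gives 14.

**Risk 2, step 10.**
- Possible failures:
  - The Felkin selectivity may be only moderate.
  - The acyl group may migrate from O7 to O8 at the chromium alkoxide stage.
  - 14 may epimerise.
- The fallback replaces substrate control on chromium by ligand control on zinc. It sets out from 19 (and uses 14) and comes back at 23.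
- Corey–Fuchs homologation of 19 (CBr4, PPh3) gives the dibromodiene F7. nBuLi then gives the enyne F8.
- Hydrozirconation with Cp2ZrHCl gives the dienylzirconocene chloride F9.
- Transmetalation with Me2Zn gives the dienyl(methyl)zinc F10.
- F10 adds to 14 at −30 °C in the presence of 10 mol % of the 3-exo-morpholinoisoborneol enantiomer that is matched to the Felkin sense. This gives the methylzinc alkoxide F11.
- A pH 7 quench of F11 gives 23.

**Risk 3, step 11.**
- Possible failures:
  - The developing peri contact between the C1 acetyl and the C8 methyl may erode the endo selectivity.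
  - The acyl group may shift at the aluminium alkoxide stage.
  - The dienylic C–O bond may ionise.
- The fallback changes the substrate. It sets out from 23 and comes back at 27.
- Et3SiOTf/2,6-lutidine at −78 °C converts 23 into the triethylsilyl ether F12.
- F12 has no alkoxide to trigger migration, and its bulky equatorial OSiEt3 group reinforces the chair-like endo transition state.
- Me2AlCl (2.5 equiv, −78 → −30 °C) cyclises F12 to the silylated decalin F13.
- TFA/CH2Cl2 removes the silyl group and the tert-butyl ester together to give 27.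

## Further compounds
F1 | step 6 | (2R,4R,5E)-2-(anilinooxy)-4-methyl-7-oxooct-5-enal | O=C[C@H](ONc1ccccc1)C[C@@H](C)/C=C/C(C)=O
F2 | step 6 | (3E,5R,7R)-7-(anilinooxy)-8-hydroxy-5-methyloct-3-en-2-one | OC[C@H](ONc1ccccc1)C[C@@H](C)/C=C/C(C)=O
F3 | step 6 | (3E,5R,7R)-7,8-dihydroxy-5-methyloct-3-en-2-one | OC[C@H](O)C[C@@H](C)/C=C/C(C)=O
F4 | step 6 | (3E,5R,7R)-8-(tert-butyldimethylsilyloxy)-7-hydroxy-5-methyloct-3-en-2-one | CC(C)(C)[Si](C)(C)OC[C@H](O)C[C@@H](C)/C=C/C(C)=O
F5 | step 6 | 5-tert-butyl 1-[(2R,4R,5E)-1-(tert-butyldimethylsilyloxy)-4-methyl-7-oxooct-5-en-2-yl] (2E)-3-methylpent-2-enedioate | CC(C)(C)[Si](C)(C)OC[C@H](OC(=O)/C=C(\C)CC(=O)OC(C)(C)C)C[C@@H](C)/C=C/C(C)=O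
F6 | step 6 | 5-tert-butyl 1-[(2R,4R,5E)-1-hydroxy-4-methyl-7-oxooct-5-en-2-yl] (2E)-3-methylpent-2-enedioate | OC[C@H](OC(=O)/C=C(\C)CC(=O)OC(C)(C)C)C[C@@H](C)/C=C/C(C)=O
F7 | step 10 | (3E,5R)-1,1-dibromo-5-methylhepta-1,3-diene | CC[C@@H](C)/C=C/C=C(Br)Br
F8 | step 10 | (3E,5R)-5-methylhept-3-en-1-yne | CC[C@@H](C)/C=C/C#C
F9 | step 10 | chlorobis(cyclopentadienyl)[(1E,3E,5R)-5-methylhepta-1,3-dienyl]zirconium | CC[C@@H](C)/C=C/C=C/[Zr+2]Cl.c1cc[cH-]c1.c1cc[cH-]c1
F10 | step 10 | methyl[(1E,3E,5R)-5-methylhepta-1,3-dienyl]zinc | CC[C@@H](C)/C=C/C=C/[Zn]C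
F11 | step 10 | methylzinc alkoxide of 23 | CC[C@@H](C)/C=C/C=C/[C@H](O[Zn]C)[C@H](OC(=O)/C=C(\C)CC(=O)OC(C)(C)C)C[C@@H](C)/C=C/C(C)=O
F12 | step 11 | 8-O-triethylsilyl ether of 23 | CC[C@@H](C)/C=C/C=C/[C@H](O[Si](CC)(CC)CC)[C@H](OC(=O)/C=C(\C)CC(=O)OC(C)(C)C)C[C@@H](C)/C=C/C(C)=O
F13 | step 11 | 5-O-triethylsilyl ether of 26 | CC[C@@H](C)[C@H]1C=C[C@H]2[C@H](O[Si](CC)(CC)CC)[C@H](OC(=O)/C=C(\C)CC(=O)OC(C)(C)C)C[C@@H](C)[C@@H]2[C@H]1C(C)=O
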